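**Plan**

- Numbering: O1–C2(syringyl)–C3(CH2OH)–O4 on ring A, enal on C7 (O1 meta and O4 para to it). The retrosynthesis cuts O1–C2 first, then the enal C=C, the O4–C4a aryl ether bond and the C2–aryl bond.
- Forward: the aryl Grignard reagent opens (R)-trityl glycidyl ether (C2–aryl), the resulting alkoxide displaces fluoride on the ring A aldehyde (O4–C4a), and a Wittig reaction adds the enal. The 1,4-dioxane, the only ring made, closes in the penultimate step, before detritylation.
- Enabling feature: benzylic C2 lies para to the free syringyl hydroxyl, so a two-electron oxidation makes it the exocyclic carbon of a p-quinone methide, within six-membered reach of O1, the ring A oxygen meta to the enal.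
- Stereochemistry: C3 is the carbinol carbon of the purchased epoxide and no bond to it is ever broken. C2 is set in the ring closure, trans to C3, by a reversible diequatorial chair-like closure; the E alkene comes from the stabilized ylide.
- Protecting groups: both phenols travel as allyl ethers, removed by zerovalent palladium without acid, so the trityl ether stays on the primary alcohol through the oxidation. A free CH2OH could otherwise attack the ipso carbon of the oxidized syringol in a five-membered spirocyclization.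

Key step: step 7

Assumption: the epoxide written C1[C@H](COCPh3)O1 is (R)-trityl glycidyl ether. Its stereocentre is spatially unchanged throughout and is labelled (R) in 5–12 and (S) at C3 of 13 and 14 only because ligand priorities change.

**Route**

Step 1
Reactants: 1 4-bromo-2,6-dimethoxyphenol
Product: 2 5-bromo-1,3-dimethoxy-2-(prop-2-en-1-yloxy)benzene
Conditions: allyl bromide, K2CO3, DMF, 50 °C
Reagents that add atoms: allyl bromide, C=CCBr
Why: Williamson O-allylation of the phenoxide; the allyl ether should tolerate organomagnesium chemistry, alkoxide base and the Wittig step, and is later removed without acid.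

Step 2
Reactants: 2 5-bromo-1,3-dimethoxy-2-(prop-2-en-1-yloxy)benzene; 3 (R)-trityl glycidyl ether
Product: 5 (2R)-1-[3,5-dimethoxy-4-(prop-2-en-1-yloxy)phenyl]-3-(triphenylmethoxy)propan-2-ol, via arylmagnesium bromide 4 (not isolated)
Conditions: Mg turnings, I2 (cat.), THF, 45 °C; then CuI (10 mol %), 3, THF, −40 to −10 °C; aq NH4Cl
Reagents that add atoms: none
Why: Grignard formation followed by CuI-catalysed (monovalent copper) SN2 opening of the terminal epoxide at its CH2 terminus; the carbinol stereocentre is not involved and is carried over from 3, and the low temperature should leave the aryl allyl ether and the trityl ether untouched.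

Step 3
Reactants: 6 4-fluoro-3-hydroxybenzaldehyde
Product: 7 4-fluoro-3-(prop-2-en-1-yloxy)benzaldehyde
Conditions: allyl bromide, K2CO3, DMF, rt
Reagents that add atoms: allyl bromide, C=CCBr
Why: Williamson O-allylation; it masks the acidic hydroxyl that would quench the alkoxide and deactivate the ring in the following SNAr reaction.

Step 4
Reactants: 5 (2R)-1-[3,5-dimethoxy-4-(prop-2-en-1-yloxy)phenyl]-3-(triphenylmethoxy)propan-2-ol; 7 4-fluoro-3-(prop-2-en-1-yloxy)benzaldehyde
Product: 8 4-{[(2R)-1-[3,5-dimethoxy-4-(prop-2-en-1-yloxy)phenyl]-3-(triphenylmethoxy)propan-2-yl]oxy}-3-(prop-2-en-1-yloxy)benzaldehyde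
Conditions: NaH, DMF, 0 °C; then 7, 0 °C to rt (40 °C if slow)
Reagents that add atoms: none
Why: Nucleophilic aromatic substitution (addition–elimination) of the preformed secondary alkoxide at the fluorine-bearing carbon para to the formyl group; the C–O bond of the stereocentre is not broken, so configuration is retained, and a trityl ether, unlike a silyl or acyl group, cannot migrate to the neighbouring alkoxide.

Step 5
Reactants: 8 4-{[(2R)-1-[3,5-dimethoxy-4-(prop-2-en-1-yloxy)phenyl]-3-(triphenylmethoxy)propan-2-yl]oxy}-3-(prop-2-en-1-yloxy)benzaldehyde; 9 (triphenylphosphoranylidene)acetaldehyde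
Product: 10 (2E)-3-[4-{[(2R)-1-[3,5-dimethoxy-4-(prop-2-en-1-yloxy)phenyl]-3-(triphenylmethoxy)propan-2-yl]oxy}-3-(prop-2-en-1-yloxy)phenyl]prop-2-enal
Conditions: 9 (1.3 equiv), toluene, 80 °C
Reagents that add atoms: none
Why: Wittig olefination with a stabilized formylmethylene ylide, which should give the E enal through reversible oxaphosphetane formation; a small excess of ylide and moderate temperature should limit a second homologation.

Step 6
Reactants: 10 (2E)-3-[4-{[(2R)-1-[3,5-dimethoxy-4-(prop-2-en-1-yloxy)phenyl]-3-(triphenylmethoxy)propan-2-yl]oxy}-3-(prop-2-en-1-yloxy)phenyl]prop-2-enal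
Product: 11 (2E)-3-[3-hydroxy-4-{[(2R)-1-(4-hydroxy-3,5-dimethoxyphenyl)-3-(triphenylmethoxy)propan-2-yl]oxy}phenyl]prop-2-enal
Conditions: Pd(PPh3)4 (5 mol %), K2CO3, degassed MeOH/THF, rt; aq NH4Cl
Reagents that add atoms: none
Why: Tsuji–Trost-type deallylation in which zerovalent palladium ionizes both aryl allyl ethers to π-allyl complexes that methanol/methoxide captures; the alkyl trityl ether and the enal are not allylic C–O electrophiles, and the absence of acid keeps the trityl group in place.

Step 7
Reactants: 11 (2E)-3-[3-hydroxy-4-{[(2R)-1-(4-hydroxy-3,5-dimethoxyphenyl)-3-(triphenylmethoxy)propan-2-yl]oxy}phenyl]prop-2-enal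
Product: 13 (2E)-3-[(2S,3S)-2-(4-hydroxy-3,5-dimethoxyphenyl)-3-[(triphenylmethoxy)methyl]-2,3-dihydro-1,4-benzodioxin-7-yl]prop-2-enal, via p-quinone methide 12 (not isolated)
Conditions: graphite anode, Pt cathode, undivided cell, constant current (about 2 F/mol), Bu4NBF4, 2,6-lutidine, MeCN/HFIP 9:1, rt
Reagents that add atoms: none
Why: Lutidine-assisted loss of two electrons and two protons from the syringol, the most electron-rich arene present (ring A is deactivated by the enal, and the methoxy-flanked, para-alkylated phenoxyl radical cannot dimerize through carbon), gives p-quinone methide 12 whose exocyclic carbon is the former benzylic C2. The closest known reaction type is the anodic or chemical (Ag2O, DDQ) benzylic functionalization of 4-alkyl-2,6-dialkoxyphenols through p-quinone methides, combined with the phenol-to-quinone-methide closure known from oxidative benzodioxane neolignan syntheses. The 1,4-dioxane closes by a 6-exo-trig oxa-1,6-addition of the ring A hydroxyl, held in reach by the preset C3–O4 ether, which forms O1–C2 and rearomatizes the syringyl ring. C2 is controlled by the fixed C3 centre: a chair-like closure with the aryl and CH2OTr groups both equatorial is preferred, and because the addition is reversible through 12 the trans (2S,3S) isomer should accumulate under thermodynamic control. The step needs chemoselectivity among two phenols and three oxygen nucleophiles; this is secured by the oxidation-potential gap between the two rings, by the trityl ether that blocks ipso attack of the primary hydroxyl, and by limiting the charge because the product phenol is itself oxidizable.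

Step 8
Reactants: 13 (2E)-3-[(2S,3S)-2-(4-hydroxy-3,5-dimethoxyphenyl)-3-[(triphenylmethoxy)methyl]-2,3-dihydro-1,4-benzodioxin-7-yl]prop-2-enal
Product: 14 (2E)-3-[(2S,3S)-2-(4-hydroxy-3,5-dimethoxyphenyl)-3-(hydroxymethyl)-2,3-dihydro-1,4-benzodioxin-7-yl]prop-2-enal
Conditions: AcOH/H2O 4:1, 50 °C
Reagents that add atoms: none
Why: SN1 acidolysis of the trityl ether with water trapping the trityl cation; the aqueous medium keeps the enal free, C3 is not involved, and any reversible opening of the p-hydroxybenzyl aryl ether at C2 should only return the more stable trans ring.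

**Compound list**

1 | 4-bromo-2,6-dimethoxyphenol | COc1cc(Br)cc(OC)c1O | starting material
2 | 5-bromo-1,3-dimethoxy-2-(prop-2-en-1-yloxy)benzene | C=CCOc1c(OC)cc(Br)cc1OC | intermediate
3 | (R)-trityl glycidyl ether, (2R)-2-[(triphenylmethoxy)methyl]oxirane | C1[C@H](COC(c2ccccc2)(c2ccccc2)c2ccccc2)O1 | starting material
4 | [3,5-dimethoxy-4-(prop-2-en-1-yloxy)phenyl]magnesium bromide | C=CCOc1c(OC)cc([Mg]Br)cc1OC | intermediate (not isolated)
5 | (2R)-1-[3,5-dimethoxy-4-(prop-2-en-1-yloxy)phenyl]-3-(triphenylmethoxy)propan-2-ol | C=CCOc1c(OC)cc(C[C@H](COC(c2ccccc2)(c2ccccc2)c2ccccc2)O)cc1OC | intermediate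
6 | 4-fluoro-3-hydroxybenzaldehyde | O=Cc1ccc(F)c(O)c1 | starting material
7 | 4-fluoro-3-(prop-2-en-1-yloxy)benzaldehyde | O=Cc1ccc(F)c(OCC=C)c1 | intermediate
8 | 4-{[(2R)-1-[3,5-dimethoxy-4-(prop-2-en-1-yloxy)phenyl]-3-(triphenylmethoxy)propan-2-yl]oxy}-3-(prop-2-en-1-yloxy)benzaldehyde | C=CCOc1c(OC)cc(C[C@H](COC(c2ccccc2)(c2ccccc2)c2ccccc2)Oc3ccc(C=O)cc3OCC=C)cc1OC | intermediate
9 | (triphenylphosphoranylidene)acetaldehyde | O=CC=P(c1ccccc1)(c1ccccc1)c1ccccc1 | starting material
10 | (2E)-3-[4-{[(2R)-1-[3,5-dimethoxy-4-(prop-2-en-1-yloxy)phenyl]-3-(triphenylmethoxy)propan-2-yl]oxy}-3-(prop-2-en-1-yloxy)phenyl]prop-2-enal | C=CCOc1c(OC)cc(C[C@H](COC(c2ccccc2)(c2ccccc2)c2ccccc2)Oc3ccc(/C=C/C=O)cc3OCC=C)cc1OC | intermediate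
11 | (2E)-3-[3-hydroxy-4-{[(2R)-1-(4-hydroxy-3,5-dimethoxyphenyl)-3-(triphenylmethoxy)propan-2-yl]oxy}phenyl]prop-2-enal | COc1cc(C[C@H](COC(c2ccccc2)(c2ccccc2)c2ccccc2)Oc3ccc(/C=C/C=O)cc3O)cc(OC)c1O | intermediate (key-step precursor)
12 | 4-{(2R)-2-[2-hydroxy-4-[(E)-3-oxoprop-1-enyl]phenoxy]-3-(triphenylmethoxy)propylidene}-2,6-dimethoxycyclohexa-2,5-dien-1-one | COC1=CC(=C[C@H](COC(c2ccccc2)(c2ccccc2)c2ccccc2)Oc3ccc(/C=C/C=O)cc3O)C=C(OC)C1=O | intermediate (not isolated)
13 | (2E)-3-[(2S,3S)-2-(4-hydroxy-3,5-dimethoxyphenyl)-3-[(triphenylmethoxy)methyl]-2,3-dihydro-1,4-benzodioxin-7-yl]prop-2-enal | COc1cc([C@@H]2Oc3cc(/C=C/C=O)ccc3O[C@H]2COC(c4ccccc4)(c5ccccc5)c6ccccc6)cc(OC)c1O | intermediate (key-step product)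
14 | (2E)-3-[(2S,3S)-2-(4-hydroxy-3,5-dimethoxyphenyl)-3-(hydroxymethyl)-2,3-dihydro-1,4-benzodioxin-7-yl]prop-2-enal | COc1cc([C@@H]2Oc3cc(/C=C/C=O)ccc3O[C@H]2CO)cc(OC)c1O | target

**Step count and risks**

Total step count: 8. Longest linear sequence: 7 steps (1, 2, 4, 5, 6, 7, 8); step 3 is a one-step branch.

Steps most likely to fail:

1. Step 7. What may go wrong:
   - further oxidation of the product phenol as it accumulates;
   - capture of the oxidized syringol at its ipso carbon or by the solvent;
   - base-promoted tautomerization of the quinone methide to an aryl enol ether, which would erase C3;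
   - incomplete trans selectivity.

   Fallback: the fallback sets out from 11 and separates oxidation from ring closure. One equivalent of DDQ in MeOH/CH2Cl2 at 0 °C should convert the 4-alkyl-2,6-dimethoxyphenol, by the known quinone methide/solvent capture, into (2E)-3-[3-hydroxy-4-{[(1RS,2S)-1-(4-hydroxy-3,5-dimethoxyphenyl)-1-methoxy-3-(triphenylmethoxy)propan-2-yl]oxy}phenyl]prop-2-enal F1; any material that cyclizes directly is already 13. Catalytic pyridinium p-toluenesulfonate in CH2Cl2 at rt should then ionize the p-hydroxybenzyl methyl ether and let the ring A phenol close the dioxane under thermodynamic (trans) control. The fallback comes back to the route at 13.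

2. Step 4. What may go wrong:
   - consumption of the aldehyde by the hindered secondary alkoxide (hemiacetal formation, hydride transfer of the Meerwein–Ponndorf–Verley kind, disproportionation by adventitious hydroxide);
   - slow substitution because the ortho allyloxy group donates into the ring.

   Fallback: the fallback sets out from 5 and uses a nitrile as the activating group. Purchased 4-fluoro-3-hydroxybenzonitrile F2 is allylated (allyl bromide, K2CO3, DMF) to 4-fluoro-3-(prop-2-en-1-yloxy)benzonitrile F3. SNAr with the sodium alkoxide of 5 (NaH, DMF) should give 4-{[(2R)-1-[3,5-dimethoxy-4-(prop-2-en-1-yloxy)phenyl]-3-(triphenylmethoxy)propan-2-yl]oxy}-3-(prop-2-en-1-yloxy)benzonitrile F4. Reduction with i-Bu2AlH (toluene, −78 °C) and hydrolysis of the imine on wet silica gel should deliver aldehyde 8, where the fallback comes back to the route.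

3. Step 5. What may go wrong:
   - sluggish olefination of the electron-rich aldehyde;
   - further homologation of the product enal by the same ylide to a dienal that is hard to separate.

   Fallback: the fallback sets out from 8 and takes an oxidation-state detour. Horner–Wadsworth–Emmons reaction with triethyl phosphonoacetate (NaH, THF, 0 °C) should give ethyl (2E)-3-[4-{[(2R)-1-[3,5-dimethoxy-4-(prop-2-en-1-yloxy)phenyl]-3-(triphenylmethoxy)propan-2-yl]oxy}-3-(prop-2-en-1-yloxy)phenyl]prop-2-enoate F5. Reduction with i-Bu2AlH (CH2Cl2, −78 °C) should give (2E)-3-[4-{[(2R)-1-[3,5-dimethoxy-4-(prop-2-en-1-yloxy)phenyl]-3-(triphenylmethoxy)propan-2-yl]oxy}-3-(prop-2-en-1-yloxy)phenyl]prop-2-en-1-ol F6. Oxidation with MnO2 (CH2Cl2, rt) returns to the route at 10.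

Further compounds
F1 | step 7 | (2E)-3-[3-hydroxy-4-{[(1RS,2S)-1-(4-hydroxy-3,5-dimethoxyphenyl)-1-methoxy-3-(triphenylmethoxy)propan-2-yl]oxy}phenyl]prop-2-enal | COc1cc(C(OC)[C@H](COC(c2ccccc2)(c2ccccc2)c2ccccc2)Oc3ccc(/C=C/C=O)cc3O)cc(OC)c1O
F2 | step 4 | 4-fluoro-3-hydroxybenzonitrile (purchased) | N#Cc1ccc(F)c(O)c1
F3 | step 4 | 4-fluoro-3-(prop-2-en-1-yloxy)benzonitrile | N#Cc1ccc(F)c(OCC=C)c1
F4 | step 4 | 4-{[(2R)-1-[3,5-dimethoxy-4-(prop-2-en-1-yloxy)phenyl]-3-(triphenylmethoxy)propan-2-yl]oxy}-3-(prop-2-en-1-yloxy)benzonitrile | C=CCOc1c(OC)cc(C[C@H](COC(c2ccccc2)(c2ccccc2)c2ccccc2)Oc3ccc(C#N)cc3OCC=C)cc1OC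
F5 | step 5 | ethyl (2E)-3-[4-{[(2R)-1-[3,5-dimethoxy-4-(prop-2-en-1-yloxy)phenyl]-3-(triphenylmethoxy)propan-2-yl]oxy}-3-(prop-2-en-1-yloxy)phenyl]prop-2-enoate | C=CCOc1c(OC)cc(C[C@H](COC(c2ccccc2)(c2ccccc2)c2ccccc2)Oc3ccc(/C=C/C(=O)OCC)cc3OCC=C)cc1OC
F6 | step 5 | (2E)-3-[4-{[(2R)-1-[3,5-dimethoxy-4-(prop-2-en-1-yloxy)phenyl]-3-(triphenylmethoxy)propan-2-yl]oxy}-3-(prop-2-en-1-yloxy)phenyl]prop-2-en-1-ol | C=CCOc1c(OC)cc(C[C@H](COC(c2ccccc2)(c2ccccc2)c2ccccc2)Oc3ccc(/C=C/CO)cc3OCC=C)cc1OC
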